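**Plan** (lactone numbering O1, C2(=O), C3(OH), C4, C5)

- Retrosynthesis: the lactone C=O and the tertiary OH are traced back, by two Baeyer–Villiger C→O exchanges, to a ring CH(vinyl) and a C–CHO of a 2-vinyl-3-formyl-3,4-dibenzyloxolane. That oxolane is cut at C5–C4 and at C2–C3 (Prins–pinacol transform) to a 4-vinyl-5-alkenyl-1,3-dioxolane, then between the two carbinol carbons to a (Z)-enal and a γ-silylallylborane, and the enal at its C=C (Still–Gennari).
- Feature used: ring oxygen O1 carries C5H2 and C2, and these two carbons sit on the two ends of the C3–C4 bond. An O-bound CH2+ (formaldehyde oxocarbenium) and an O-bound migrating carbon can therefore be added across a C3=C4 alkene that already holds both benzyl groups.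
- Forward order: (Z)-alkene, anti diol, 1,3-dioxolane (temporary ring), oxane cation, oxolane by ring contraction (one operation), excision of the vinyl and formyl helpers, lactone, free phenols.
- Stereochemistry: the Ipc2B allylboration sets the vinyl carbinol center, which selects the alkene face in the chair (C4). The Z geometry puts formyl cis and benzyl trans to the C4 benzyl (C3). The 1,2-shift and both Baeyer–Villiger steps go with retention.

Key step: step 10

Remark: the target is read as the (3S,4S) lactone (benzyl groups trans, tertiary OH cis to the C4 benzyl); both phenols are carried as benzyl ethers, and compounds 3, 8, 17 and 20 are used as mixtures at the centers left unspecified.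

**Route**

Step 1
Reactants: 1 eugenol (4-allyl-2-methoxyphenol)
Product: 2 4-allyl-1-(benzyloxy)-2-methoxybenzene
Conditions: BnBr, K2CO3, acetone, reflux
Reagents that add atoms: benzyl bromide, BrCc1ccccc1
Why: Williamson ether synthesis, the phenoxide displacing bromide from the benzylic halide, masks the phenol for the organometallic, Lewis acid and peracid steps.

Step 2
Reactants: 2 4-allyl-1-(benzyloxy)-2-methoxybenzene
Product: 4 [4-(benzyloxy)-3-methoxyphenyl]acetaldehyde, via secondary ozonide 3 (not isolated)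
Conditions: O3, CH2Cl2, −78 °C; then PPh3, −78 °C → rt
Reagents that add atoms: ozone, [O-][O+]=O
Why: Ozonolysis (Criegee mechanism) with reductive work-up cuts the terminal alkene to the arylacetaldehyde, the alkoxyarene reacting far more slowly at −78 °C.

Step 3
Reactants: 5 [4-(benzyloxy)-3-methoxyphenyl]methanol
Product: 6 1-(benzyloxy)-4-(bromomethyl)-2-methoxybenzene
Conditions: PBr3, Et2O, 0 °C
Reagents that add atoms: phosphorus tribromide, BrP(Br)Br
Why: Standard bromination of an electron-rich benzylic alcohol through its bromophosphite (SN2 by bromide) should give the reactive benzylic bromide, to be used crude.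

Step 4
Reactants: 7 methyl 2-[bis(2,2,2-trifluoroethoxy)phosphoryl]acetate; 6 1-(benzyloxy)-4-(bromomethyl)-2-methoxybenzene
Product: 8 methyl 3-[4-(benzyloxy)-3-methoxyphenyl]-2-[bis(2,2,2-trifluoroethoxy)phosphoryl]propanoate (racemic)
Conditions: NaH, THF–DMF, 0 °C → rt
Reagents that add atoms: none
Why: C-alkylation of the sodium salt of the stabilized phosphonoacetate (SN2 on the benzylic bromide) gives the α-substituted olefination reagent; its stereocenter is racemic and is destroyed in step 5.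

Step 5
Reactants: 8 methyl 3-[4-(benzyloxy)-3-methoxyphenyl]-2-[bis(2,2,2-trifluoroethoxy)phosphoryl]propanoate; 4 [4-(benzyloxy)-3-methoxyphenyl]acetaldehyde
Product: 9 methyl (2Z)-4-[4-(benzyloxy)-3-methoxyphenyl]-2-{[4-(benzyloxy)-3-methoxyphenyl]methyl}but-2-enoate
Conditions: KN(SiMe3)2, 18-crown-6, THF, −78 °C
Reagents that add atoms: none
Why: Still–Gennari variant of the Horner–Wadsworth–Emmons olefination: the electron-poor bis(trifluoroethyl) phosphonate under dissociating conditions eliminates from the kinetic adduct and should give the (Z)-trisubstituted ester, with the ester cis to the new CH2Ar group.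

Step 6
Reactants: 9 methyl (2Z)-4-[4-(benzyloxy)-3-methoxyphenyl]-2-{[4-(benzyloxy)-3-methoxyphenyl]methyl}but-2-enoate
Product: 10 (2Z)-4-[4-(benzyloxy)-3-methoxyphenyl]-2-{[4-(benzyloxy)-3-methoxyphenyl]methyl}but-2-en-1-ol
Conditions: i-Bu2AlH, CH2Cl2, −78 °C; aq. potassium sodium tartrate
Reagents that add atoms: none
Why: 1,2-Reduction of the unsaturated ester by the aluminium hydride gives the allylic alcohol without touching the alkene geometry.

Step 7
Reactants: 10 (2Z)-4-[4-(benzyloxy)-3-methoxyphenyl]-2-{[4-(benzyloxy)-3-methoxyphenyl]methyl}but-2-en-1-ol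
Product: 11 (2Z)-4-[4-(benzyloxy)-3-methoxyphenyl]-2-{[4-(benzyloxy)-3-methoxyphenyl]methyl}but-2-enal
Conditions: MnO2, CH2Cl2, rt
Reagents that add atoms: none
Why: Chemoselective allylic oxidation with MnO2 under neutral conditions should give the enal with the Z geometry retained.

Step 8
Reactants: 11 (2Z)-4-[4-(benzyloxy)-3-methoxyphenyl]-2-{[4-(benzyloxy)-3-methoxyphenyl]methyl}but-2-enal; 12 allyl(diisopropylamino)dimethylsilane
Product: 14 (3S,4R,5Z)-7-[4-(benzyloxy)-3-methoxyphenyl]-5-{[4-(benzyloxy)-3-methoxyphenyl]methyl}hepta-1,5-diene-3,4-diol, via borinate adduct 13 (not isolated)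
Conditions: 12, n-BuLi, TMEDA, Et2O, 0 °C; (−)-Ipc2BOMe (from (+)-α-pinene), −78 °C; BF3·OEt2; 11, −78 °C; then 30% H2O2, KF, KHCO3, THF–MeOH, rt
Reagents that add atoms: hydrogen peroxide, OO
Why: Brown-type asymmetric allylboration with an (E)-γ-silylallyl reagent followed by Tamao–Fleming oxidation: the chair Zimmerman–Traxler transition state gives the anti β-hydroxy allylsilane, the isopinocampheyl groups select the aldehyde face (carbinol R), and C–Si oxidation with retention gives the (3S,4R) anti diol.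

Step 9
Reactants: 14 (3S,4R,5Z)-7-[4-(benzyloxy)-3-methoxyphenyl]-5-{[4-(benzyloxy)-3-methoxyphenyl]methyl}hepta-1,5-diene-3,4-diol
Product: 15 (4S,5R)-5-{(2Z)-1,4-bis[4-(benzyloxy)-3-methoxyphenyl]but-2-en-2-yl}-4-ethenyl-1,3-dioxolane
Conditions: CH2Br2, NaH, DMF, 0 °C → rt
Reagents that add atoms: dibromomethane, BrCBr
Why: Double Williamson alkylation of the diol dianion closes the methylene acetal (a cis-4,5-disubstituted dioxolane) under basic conditions that spare the acid-labile doubly allylic diol; no stereocenter is touched.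

Step 10
Reactants: 15 (4S,5R)-5-{(2Z)-1,4-bis[4-(benzyloxy)-3-methoxyphenyl]but-2-en-2-yl}-4-ethenyl-1,3-dioxolane
Product: 16 (2S,3S,4R)-3,4-bis{[4-(benzyloxy)-3-methoxyphenyl]methyl}-2-ethenyloxolane-3-carbaldehyde
Conditions: SnCl4, CH2Cl2, −78 → −20 °C; aq. NaHCO3
Reagents that add atoms: none
Why: SnCl4 opens the acetal between the CH2 carbon and the oxygen on the alkenyl-bearing carbon, the formaldehyde oxocarbenium ion left on the oxygen of the vinyl-bearing carbon is attacked by the trisubstituted alkene in a chair (Prins step, bond CH2–C4), and in the tertiary cation so formed the ring bond from the stannyloxy carbon to the vinyl-bearing carbon, which lies parallel to the bond just made, shifts to the cationic carbon (pinacol step, bond C2–C3) and releases the formyl group. The closest known reaction type is the Lewis acid promoted Prins cyclization–pinacol rearrangement of 4-alkenyl-1,3-dioxolanes to 3-acyltetrahydrofurans, which can also be read as a 2-oxonia-Cope rearrangement followed by aldol closure. An oxane ring is closed 6-endo-trig on the alkene and the oxolane then arises by ring contraction through the 1,2-alkyl shift, not by a direct five-ring closure. The new tertiary center C4 is controlled by the vinyl-bearing stereocenter, which sits equatorial in the chair (with the anti acetal the C–OSn bond is equatorial too, so only the alkene benzyl is axial) and so selects one alkene face; the quaternary center C3 is controlled by the alkene geometry, because both new bonds reach the same face of the alkene and the Z arrangement therefore leaves formyl cis and benzyl trans to the C4 benzyl group, while the migrating carbon keeps its configuration. The step needs the productive acetal opening and a shift that outruns proton loss, arene capture and the stereochemically looser oxonia-Cope/aldol path: only the oxocarbenium ion on the vinyl-side oxygen can reach the nucleophilic trisubstituted alkene through a six-membered transition state (the other ion finds only the unreactive vinyl group and recloses), and the donor C–OSn bond next to a tertiary cation should make the shift very fast.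

Step 11
Reactants: 16 (2S,3S,4R)-3,4-bis{[4-(benzyloxy)-3-methoxyphenyl]methyl}-2-ethenyloxolane-3-carbaldehyde
Product: 18 (2R,3S,4R)-3,4-bis{[4-(benzyloxy)-3-methoxyphenyl]methyl}oxolane-2,3-dicarbaldehyde, via secondary ozonide 17 (not isolated)
Conditions: O3, CH2Cl2, −78 °C; then PPh3, −78 °C → rt (anhydrous work-up, used crude)
Reagents that add atoms: ozone, [O-][O+]=O
Why: Ozonolysis of the only remaining alkene (the vinyl helper) with reductive work-up gives the α-alkoxy aldehyde, the arenes and the neopentyl-type aldehyde being spared at −78 °C.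

Step 12
Reactants: 18 (2R,3S,4R)-3,4-bis{[4-(benzyloxy)-3-methoxyphenyl]methyl}oxolane-2,3-dicarbaldehyde
Product: 20 (3S,4S)-3,4-bis{[4-(benzyloxy)-3-methoxyphenyl]methyl}oxolane-2,3-diol (anomer mixture), via bis-formate 19 (not isolated)
Conditions: mCPBA, Na2HPO4, CH2Cl2, 0 °C → rt; then KHCO3, MeOH, rt
Reagents that add atoms: 3-chloroperoxybenzoic acid, OOC(=O)c1cccc(Cl)c1
Why: Double Baeyer–Villiger oxidation of aldehydes: in each Criegee adduct the electron-rich carbon (the α-alkoxy ring carbon and the tertiary alkyl carbon) should migrate ahead of hydrogen with retention, and mild methanolysis of the two formates then unveils the lactol and the tertiary alcohol.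

Step 13
Reactants: 20 (3S,4S)-3,4-bis{[4-(benzyloxy)-3-methoxyphenyl]methyl}oxolane-2,3-diol
Product: 21 (3S,4S)-3,4-bis{[4-(benzyloxy)-3-methoxyphenyl]methyl}-3-hydroxyoxolan-2-one
Conditions: Ag2CO3 on Celite, toluene, reflux
Reagents that add atoms: none
Why: Fétizon oxidation oxidizes the lactol selectively to the γ-lactone and cannot oxidize the tertiary alcohol, and it avoids the glycol cleavage that periodate- or iodine-based oxidants could cause.

Step 14
Reactants: 21 (3S,4S)-3,4-bis{[4-(benzyloxy)-3-methoxyphenyl]methyl}-3-hydroxyoxolan-2-one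
Product: 22 (3S,4S)-3-hydroxy-3,4-bis[(4-hydroxy-3-methoxyphenyl)methyl]oxolan-2-one
Conditions: H2 (1 atm), Pd/C, EtOAc–MeOH, rt
Reagents that add atoms: none
Why: Catalytic hydrogenolysis of the two aryl benzyl ethers frees the phenols, while the lactone, the tertiary alcohol and both stereocenters are inert.

**Compound list**

1 | eugenol (4-allyl-2-methoxyphenol) | C=CCc1ccc(O)c(OC)c1 | starting material
2 | 4-allyl-1-(benzyloxy)-2-methoxybenzene | C=CCc1ccc(OCc2ccccc2)c(OC)c1 | intermediate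
3 | 3-{[4-(benzyloxy)-3-methoxyphenyl]methyl}-1,2,4-trioxolane (secondary ozonide, not isolated) | C1OC(Cc2ccc(OCc3ccccc3)c(OC)c2)OO1 | intermediate
4 | [4-(benzyloxy)-3-methoxyphenyl]acetaldehyde | O=CCc1ccc(OCc2ccccc2)c(OC)c1 | intermediate
5 | [4-(benzyloxy)-3-methoxyphenyl]methanol | OCc1ccc(OCc2ccccc2)c(OC)c1 | starting material
6 | 1-(benzyloxy)-4-(bromomethyl)-2-methoxybenzene | BrCc1ccc(OCc2ccccc2)c(OC)c1 | intermediate
7 | methyl 2-[bis(2,2,2-trifluoroethoxy)phosphoryl]acetate | COC(=O)CP(=O)(OCC(F)(F)F)OCC(F)(F)F | starting material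
8 | methyl 3-[4-(benzyloxy)-3-methoxyphenyl]-2-[bis(2,2,2-trifluoroethoxy)phosphoryl]propanoate (racemic) | COC(=O)C(Cc1ccc(OCc2ccccc2)c(OC)c1)P(=O)(OCC(F)(F)F)OCC(F)(F)F | intermediate
9 | methyl (2Z)-4-[4-(benzyloxy)-3-methoxyphenyl]-2-{[4-(benzyloxy)-3-methoxyphenyl]methyl}but-2-enoate | COC(=O)/C(Cc1ccc(OCc2ccccc2)c(OC)c1)=C\Cc1ccc(OCc2ccccc2)c(OC)c1 | intermediate
10 | (2Z)-4-[4-(benzyloxy)-3-methoxyphenyl]-2-{[4-(benzyloxy)-3-methoxyphenyl]methyl}but-2-en-1-ol | OC/C(Cc1ccc(OCc2ccccc2)c(OC)c1)=C\Cc1ccc(OCc2ccccc2)c(OC)c1 | intermediate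
11 | (2Z)-4-[4-(benzyloxy)-3-methoxyphenyl]-2-{[4-(benzyloxy)-3-methoxyphenyl]methyl}but-2-enal | O=C/C(Cc1ccc(OCc2ccccc2)c(OC)c1)=C\Cc1ccc(OCc2ccccc2)c(OC)c1 | intermediate
12 | allyl(diisopropylamino)dimethylsilane | C=CC[Si](C)(C)N(C(C)C)C(C)C | starting material
13 | (3S,4R,5Z)-7-[4-(benzyloxy)-3-methoxyphenyl]-5-{[4-(benzyloxy)-3-methoxyphenyl]methyl}-3-[(diisopropylamino)dimethylsilyl]hepta-1,5-dien-4-yl bis[(1R,2S,3R,5R)-pinan-3-yl]borinate (not isolated) | C=C[C@H]([Si](C)(C)N(C(C)C)C(C)C)[C@H](OB([C@@H]1C[C@@H]2C[C@H]([C@H]1C)C2(C)C)[C@@H]1C[C@@H]2C[C@H]([C@H]1C)C2(C)C)/C(Cc1ccc(OCc2ccccc2)c(OC)c1)=C\Cc1ccc(OCc2ccccc2)c(OC)c1 | intermediate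
14 | (3S,4R,5Z)-7-[4-(benzyloxy)-3-methoxyphenyl]-5-{[4-(benzyloxy)-3-methoxyphenyl]methyl}hepta-1,5-diene-3,4-diol | C=C[C@H](O)[C@H](O)/C(Cc1ccc(OCc2ccccc2)c(OC)c1)=C\Cc1ccc(OCc2ccccc2)c(OC)c1 | intermediate
15 | (4S,5R)-5-{(2Z)-1,4-bis[4-(benzyloxy)-3-methoxyphenyl]but-2-en-2-yl}-4-ethenyl-1,3-dioxolane | C=C[C@@H]1OCO[C@@H]1/C(Cc1ccc(OCc2ccccc2)c(OC)c1)=C\Cc1ccc(OCc2ccccc2)c(OC)c1 | intermediate
16 | (2S,3S,4R)-3,4-bis{[4-(benzyloxy)-3-methoxyphenyl]methyl}-2-ethenyloxolane-3-carbaldehyde | C=C[C@@H]1OC[C@H](Cc2ccc(OCc3ccccc3)c(OC)c2)[C@]1(Cc1ccc(OCc2ccccc2)c(OC)c1)C=O | intermediate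
17 | (2R,3S,4R)-3,4-bis{[4-(benzyloxy)-3-methoxyphenyl]methyl}-2-(1,2,4-trioxolan-3-yl)oxolane-3-carbaldehyde (secondary ozonide, not isolated) | C1OC(OO1)[C@@H]1OC[C@H](Cc2ccc(OCc3ccccc3)c(OC)c2)[C@]1(Cc1ccc(OCc2ccccc2)c(OC)c1)C=O | intermediate
18 | (2R,3S,4R)-3,4-bis{[4-(benzyloxy)-3-methoxyphenyl]methyl}oxolane-2,3-dicarbaldehyde | O=C[C@@H]1OC[C@H](Cc2ccc(OCc3ccccc3)c(OC)c2)[C@]1(Cc1ccc(OCc2ccccc2)c(OC)c1)C=O | intermediate
19 | (2S,3S,4S)-3,4-bis{[4-(benzyloxy)-3-methoxyphenyl]methyl}oxolane-2,3-diyl diformate (not isolated) | O=CO[C@@H]1OC[C@H](Cc2ccc(OCc3ccccc3)c(OC)c2)[C@]1(Cc1ccc(OCc2ccccc2)c(OC)c1)OC=O | intermediate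
20 | (3S,4S)-3,4-bis{[4-(benzyloxy)-3-methoxyphenyl]methyl}oxolane-2,3-diol (anomer mixture) | OC1OC[C@H](Cc2ccc(OCc3ccccc3)c(OC)c2)[C@]1(Cc1ccc(OCc2ccccc2)c(OC)c1)O | intermediate
21 | (3S,4S)-3,4-bis{[4-(benzyloxy)-3-methoxyphenyl]methyl}-3-hydroxyoxolan-2-one | O=C1OC[C@H](Cc2ccc(OCc3ccccc3)c(OC)c2)[C@]1(Cc1ccc(OCc2ccccc2)c(OC)c1)O | intermediate
22 | (3S,4S)-3-hydroxy-3,4-bis[(4-hydroxy-3-methoxyphenyl)methyl]oxolan-2-one | COc1cc(C[C@H]2COC(=O)[C@]2(O)Cc2ccc(O)c(OC)c2)ccc1O | target

**Totals**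

Total step count: 14. Longest linear sequence: 12 steps (steps 3 to 14 from 5, or steps 1, 2 and 5 to 14 from 1).

**Steps most likely to fail**

1. Step 10. Stereochemical fidelity may be lost if the cascade leaks into the ring-flipped chair or into the oxonia-Cope/aldol path. The allylic C–O bond may also ionize, or the tertiary cation may be captured by the electron-rich ring before the shift. Fallback, which sets out from 10 and comes back at 21, using known epoxide chemistry to set both centers: Sharpless asymmetric epoxidation of 10 (Ti(OiPr)4, D-(−)-diethyl tartrate, t-BuOOH, 4 Å sieves, CH2Cl2, −20 °C) should give [(2R,3S)-2,3-bis{[4-(benzyloxy)-3-methoxyphenyl]methyl}oxiran-2-yl]methanol F1. Copper-catalyzed opening with vinylmagnesium bromide (CuI, THF, −30 °C) at the less substituted oxirane carbon, with inversion, should give (2S,3S)-2,3-bis{[4-(benzyloxy)-3-methoxyphenyl]methyl}pent-4-ene-1,2-diol F2. Oxidation of the primary alcohol (TEMPO, NaOCl cat., NaClO2, buffered MeCN–water) should give (2S,3S)-2,3-bis{[4-(benzyloxy)-3-methoxyphenyl]methyl}-2-hydroxypent-4-enoic acid F3. Ozonolysis with NaBH4 work-up should give (2S,3S)-2,3-bis{[4-(benzyloxy)-3-methoxyphenyl]methyl}-2,4-dihydroxybutanoic acid F4, which closes to 21 on acidification.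

2. Step 12. Hydrogen instead of carbon may migrate at the hindered aldehyde (over-oxidation to the acid), and the cis-dialdehyde may hydrate and cyclize before oxidation. Fallback, which sets out from 16 and comes back at 20, making the tertiary oxygenation a ketone Baeyer–Villiger: MeMgBr (THF, −78 °C) on 16 should give 1-[(2S,3R,4R)-3,4-bis{[4-(benzyloxy)-3-methoxyphenyl]methyl}-2-ethenyloxolan-3-yl]ethan-1-ol F5 (carbinol epimers). Dess–Martin periodinane should give the methyl ketone 1-[(2S,3S,4R)-3,4-bis{[4-(benzyloxy)-3-methoxyphenyl]methyl}-2-ethenyloxolan-3-yl]ethan-1-one F6. Ozonolysis (O3, then PPh3) should give (2R,3S,4R)-3-acetyl-3,4-bis{[4-(benzyloxy)-3-methoxyphenyl]methyl}oxolane-2-carbaldehyde F7. mCPBA, in which the tertiary carbon migrates ahead of methyl, should give (2S,3S,4S)-3,4-bis{[4-(benzyloxy)-3-methoxyphenyl]methyl}-2-(formyloxy)oxolan-3-yl acetate F8, and K2CO3 in MeOH then gives 20.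

3. Step 8. Facial selection on the α-branched (Z)-enal may be incomplete, and the β-hydroxy silane may eliminate (Peterson type) during the C–Si oxidation. Fallback, which sets out from 11 and comes back at 16, carrying the oxocarbenium precursor as a methoxymethyl ether: Brown alkoxyallylboration of 11 with allyl methoxymethyl ether (s-BuLi, (+)-Ipc2BOMe, BF3·OEt2, −78 °C; NaOH, H2O2) should give the syn adduct (3S,4S,5Z)-7-[4-(benzyloxy)-3-methoxyphenyl]-5-{[4-(benzyloxy)-3-methoxyphenyl]methyl}-3-(methoxymethoxy)hepta-1,5-dien-4-ol F9. Dess–Martin periodinane should give (3S,5Z)-7-[4-(benzyloxy)-3-methoxyphenyl]-5-{[4-(benzyloxy)-3-methoxyphenyl]methyl}-3-(methoxymethoxy)hepta-1,5-dien-4-one F10. Chelation-controlled reduction with Zn(BH4)2 (Et2O, −30 °C) should give the anti alcohol (3S,4R,5Z)-7-[4-(benzyloxy)-3-methoxyphenyl]-5-{[4-(benzyloxy)-3-methoxyphenyl]methyl}-3-(methoxymethoxy)hepta-1,5-dien-4-ol F11. SnCl4 (CH2Cl2, −78 → −20 °C) then ionizes the methoxymethyl ether to the same oxocarbenium ion and should deliver 16.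

Further compounds
F1 | step 10 | [(2R,3S)-2,3-bis{[4-(benzyloxy)-3-methoxyphenyl]methyl}oxiran-2-yl]methanol | OC[C@@]1(Cc2ccc(OCc3ccccc3)c(OC)c2)O[C@H]1Cc1ccc(OCc2ccccc2)c(OC)c1
F2 | step 10 | (2S,3S)-2,3-bis{[4-(benzyloxy)-3-methoxyphenyl]methyl}pent-4-ene-1,2-diol | OC[C@](O)(Cc1ccc(OCc2ccccc2)c(OC)c1)[C@@H](Cc1ccc(OCc2ccccc2)c(OC)c1)C=C
F3 | step 10 | (2S,3S)-2,3-bis{[4-(benzyloxy)-3-methoxyphenyl]methyl}-2-hydroxypent-4-enoic acid | OC(=O)[C@](O)(Cc1ccc(OCc2ccccc2)c(OC)c1)[C@@H](Cc1ccc(OCc2ccccc2)c(OC)c1)C=C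
F4 | step 10 | (2S,3S)-2,3-bis{[4-(benzyloxy)-3-methoxyphenyl]methyl}-2,4-dihydroxybutanoic acid | OC(=O)[C@](O)(Cc1ccc(OCc2ccccc2)c(OC)c1)[C@@H](Cc1ccc(OCc2ccccc2)c(OC)c1)CO
F5 | step 12 | 1-[(2S,3R,4R)-3,4-bis{[4-(benzyloxy)-3-methoxyphenyl]methyl}-2-ethenyloxolan-3-yl]ethan-1-ol (carbinol epimers) | C=C[C@@H]1OC[C@H](Cc2ccc(OCc3ccccc3)c(OC)c2)[C@]1(Cc1ccc(OCc2ccccc2)c(OC)c1)C(C)O
F6 | step 12 | 1-[(2S,3S,4R)-3,4-bis{[4-(benzyloxy)-3-methoxyphenyl]methyl}-2-ethenyloxolan-3-yl]ethan-1-one | C=C[C@@H]1OC[C@H](Cc2ccc(OCc3ccccc3)c(OC)c2)[C@]1(Cc1ccc(OCc2ccccc2)c(OC)c1)C(C)=O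
F7 | step 12 | (2R,3S,4R)-3-acetyl-3,4-bis{[4-(benzyloxy)-3-methoxyphenyl]methyl}oxolane-2-carbaldehyde | O=C[C@@H]1OC[C@H](Cc2ccc(OCc3ccccc3)c(OC)c2)[C@]1(Cc1ccc(OCc2ccccc2)c(OC)c1)C(C)=O
F8 | step 12 | (2S,3S,4S)-3,4-bis{[4-(benzyloxy)-3-methoxyphenyl]methyl}-2-(formyloxy)oxolan-3-yl acetate | O=CO[C@@H]1OC[C@H](Cc2ccc(OCc3ccccc3)c(OC)c2)[C@]1(Cc1ccc(OCc2ccccc2)c(OC)c1)OC(C)=O
F9 | step 8 | (3S,4S,5Z)-7-[4-(benzyloxy)-3-methoxyphenyl]-5-{[4-(benzyloxy)-3-methoxyphenyl]methyl}-3-(methoxymethoxy)hepta-1,5-dien-4-ol | C=C[C@H](OCOC)[C@@H](O)/C(Cc1ccc(OCc2ccccc2)c(OC)c1)=C\Cc1ccc(OCc2ccccc2)c(OC)c1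
F10 | step 8 | (3S,5Z)-7-[4-(benzyloxy)-3-methoxyphenyl]-5-{[4-(benzyloxy)-3-methoxyphenyl]methyl}-3-(methoxymethoxy)hepta-1,5-dien-4-one | C=C[C@H](OCOC)C(=O)/C(Cc1ccc(OCc2ccccc2)c(OC)c1)=C\Cc1ccc(OCc2ccccc2)c(OC)c1
F11 | step 8 | (3S,4R,5Z)-7-[4-(benzyloxy)-3-methoxyphenyl]-5-{[4-(benzyloxy)-3-methoxyphenyl]methyl}-3-(methoxymethoxy)hepta-1,5-dien-4-ol | C=C[C@H](OCOC)[C@H](O)/C(Cc1ccc(OCc2ccccc2)c(OC)c1)=C\Cc1ccc(OCc2ccccc2)c(OC)c1
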